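**Strategy.** The only unsaturation of ring B is the C6=C7 bond (eudesmane numbering), and its C7 terminus also holds the C8 carbonyl and the hydroxyisopropyl carbon C11; the route therefore makes this bond last. One ruthenium-catalysed ring-closing metathesis joins a C5 vinyl group to the methylene of an α-substituted enone attached through C9 to C10, forming the enone of ring B on a complete ring A with loss of ethene. The substrate is a cyclohexane bearing the C3/C4 cis-diol as acetonide, the C4 and C10 methyls, and trans-disposed C5 vinyl and C10 CH2C(=O)C(=CH2)C(Me)2OSiEt3 arms; C10 and C5 are set by two Claisen rearrangements with chirality transfer.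

Key step: step 17

Remark (assumption): positions are named in eudesmane numbering and β is the face of the C10 methyl group; compounds 22 and 23 have the same configuration as the target, (3R,4S,5R,10R); alcohol 21 is carried as both C8 epimers because that carbon is oxidised in step 16; hydrazone 19 is drawn without C=N geometry.

**Route**

Step 1
Reactants: 1 3-methylcyclohex-2-en-1-one
Product: 2 (1R)-3-methylcyclohex-2-en-1-ol
Conditions: (S)-2-methyl-CBS-oxazaborolidine (10 mol %), catecholborane, toluene, −78 °C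
Reagents that add atoms: none
Why: CBS reduction: the oxazaborolidine–borane complex binds the carbonyl with the alkenyl side as the large group and delivers hydride to one face, which should set the (R)-carbinol centre that is relayed to C10 in step 2.

Step 2
Reactants: 2 (1R)-3-methylcyclohex-2-en-1-ol
Product: 4 ethyl 2-[(1R)-1-methylcyclohex-2-en-1-yl]acetate, via ketene acetal 3 (not isolated)
Conditions: MeC(OEt)3 (5 equiv), EtCO2H (cat.), 140 °C, EtOH distilled off
Reagents that add atoms: triethyl orthoacetate, CC(OCC)(OCC)OCC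
Why: Johnson–Claisen rearrangement: orthoester exchange gives ketene acetal 3, whose suprafacial [3,3]-shift transfers the C–O stereocentre to the new quaternary C10, the acetate arm entering on the face (α) that the oxygen leaves.

Step 3
Reactants: 4 ethyl 2-[(1R)-1-methylcyclohex-2-en-1-yl]acetate
Product: 5 ethyl 2-[(1R)-1-methyl-4-oxocyclohex-2-en-1-yl]acetate
Conditions: Rh2(cap)4 (cap = caprolactamate, 1 mol %), t-BuOOH, K2CO3 (cat.), CH2Cl2, rt
Reagents that add atoms: tert-butyl hydroperoxide, CC(C)(C)OO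
Why: Rhodium-catalysed allylic C–H oxidation with tert-butyl hydroperoxide: the only allylic hydrogens are on C3 (the other allylic carbon, C10, is quaternary) and the peroxy radical should couple at this unhindered terminus, giving the C3 enone without touching C10.

Step 4
Reactants: 5 ethyl 2-[(1R)-1-methyl-4-oxocyclohex-2-en-1-yl]acetate
Product: 6 ethyl 2-[(1R)-3-iodo-1-methyl-4-oxocyclohex-2-en-1-yl]acetate
Conditions: I2, pyridine, CH2Cl2, 0 °C to rt
Reagents that add atoms: iodine, II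
Why: α-Iodination of an enone by pyridine-mediated addition, iodination and elimination (Baylis–Hillman-type), a reaction established for 4,4-disubstituted cyclohexenones.

Step 5
Reactants: 6 ethyl 2-[(1R)-3-iodo-1-methyl-4-oxocyclohex-2-en-1-yl]acetate
Product: 7 ethyl 2-[(1R)-1,3-dimethyl-4-oxocyclohex-2-en-1-yl]acetate
Conditions: MeB(OH)2, PdCl2(dppf) (5 mol %), K3PO4, THF/H2O, 65 °C
Reagents that add atoms: methylboronic acid, CB(O)O
Why: Suzuki–Miyaura cross-coupling of the α-iodoenone places the C4 methyl on an sp2 carbon, so no stereocentre is involved.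

Step 6
Reactants: 7 ethyl 2-[(1R)-1,3-dimethyl-4-oxocyclohex-2-en-1-yl]acetate
Product: 8 ethyl 2-[(1R,4S)-4-hydroxy-1,3-dimethylcyclohex-2-en-1-yl]acetate
Conditions: (R)-2-methyl-CBS-oxazaborolidine (20 mol %), catecholborane, toluene, −78 to −40 °C
Reagents that add atoms: none
Why: CBS reduction: with the methyl-bearing alkene carbon as the large group the (R)-catalyst should give the (S)-carbinol (C3 oxygen β, cis to the C10 methyl) under reagent control, and any material of the wrong C10 configuration becomes a separable diastereomer.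

Step 7
Reactants: 8 ethyl 2-[(1R,4S)-4-hydroxy-1,3-dimethylcyclohex-2-en-1-yl]acetate
Product: 10 ethyl 2-[(1R,2R)-2-[2-(dimethylamino)-2-oxoethyl]-1,3-dimethylcyclohex-3-en-1-yl]acetate, via ketene aminoacetal 9 (not isolated)
Conditions: MeC(OMe)2NMe2 (4 equiv), xylenes, 140 °C
Reagents that add atoms: N,N-dimethylacetamide dimethyl acetal, COC(C)(OC)N(C)C
Why: Eschenmoser–Claisen rearrangement: ketene aminoacetal 9 rearranges suprafacially, so the acetamide arm is delivered to C5 on the β face from which the C3 oxygen departs, trans to the C10 acetate arm and cis to the smaller C10 methyl, while the alkene moves to C3=C4.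

Step 8
Reactants: 10 ethyl 2-[(1R,2R)-2-[2-(dimethylamino)-2-oxoethyl]-1,3-dimethylcyclohex-3-en-1-yl]acetate
Product: 11 ethyl 2-[(1R,2R,3S,4R)-2-[2-(dimethylamino)-2-oxoethyl]-3,4-dihydroxy-1,3-dimethylcyclohexyl]acetate
Conditions: OsO4 (5 mol %), N-methylmorpholine N-oxide, acetone/H2O, rt
Reagents that add atoms: osmium tetroxide, O=[Os](=O)(=O)=O; N-methylmorpholine N-oxide, C[N+]1([O-])CCOCC1; water, O
Why: Upjohn dihydroxylation: syn addition of OsO4 to the only alkene should occur anti to the adjacent C5 substituent (α face), fixing the cis C3 and C4 oxygens with the C4 methyl β.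

Step 9
Reactants: 11 ethyl 2-[(1R,2R,3S,4R)-2-[2-(dimethylamino)-2-oxoethyl]-3,4-dihydroxy-1,3-dimethylcyclohexyl]acetate
Product: 12 ethyl 2-[(3aS,4R,5R,7aR)-4-[2-(dimethylamino)-2-oxoethyl]-2,2,3a,5-tetramethylhexahydro-1,3-benzodioxol-5-yl]acetate
Conditions: Me2C(OMe)2, PPTS (cat.), CH2Cl2, rt
Reagents that add atoms: 2,2-dimethoxypropane, COC(C)(C)OC
Why: Acid-catalysed transketalisation ties the cis-diol into a five-membered acetonide, which masks both hydroxyls through the reductions, oxidations and the organolithium addition.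

Step 10
Reactants: 12 ethyl 2-[(3aS,4R,5R,7aR)-4-[2-(dimethylamino)-2-oxoethyl]-2,2,3a,5-tetramethylhexahydro-1,3-benzodioxol-5-yl]acetate
Product: 13 2-[(3aS,4R,5R,7aR)-4-[2-(dimethylamino)ethyl]-2,2,3a,5-tetramethylhexahydro-1,3-benzodioxol-5-yl]ethan-1-ol
Conditions: LiAlH4, THF, 0 °C to reflux
Reagents that add atoms: none
Why: Hydride reduction with LiAlH4 takes the ethyl ester to the primary alcohol and the tertiary amide to the tertiary amine in one operation, which differentiates the two arms by functional group and touches no stereocentre.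

Step 11
Reactants: 13 2-[(3aS,4R,5R,7aR)-4-[2-(dimethylamino)ethyl]-2,2,3a,5-tetramethylhexahydro-1,3-benzodioxol-5-yl]ethan-1-ol
Product: 15 2-[(3aS,4R,5R,7aR)-4-ethenyl-2,2,3a,5-tetramethylhexahydro-1,3-benzodioxol-5-yl]ethan-1-ol, via amine N-oxide 14 (not isolated)
Conditions: mCPBA (1.0 equiv), CH2Cl2, 0 °C; filtration through basic alumina; then toluene, 110 °C
Reagents that add atoms: mCPBA, OOC(=O)c1cccc(Cl)c1 (its oxygen is held by N-oxide 14 only)
Why: Cope elimination: N-oxidation and thermal syn-elimination of N,N-dimethylhydroxylamine, for which the only β-hydrogens are on C6, unveils the C5 vinyl group without acid or base.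

Step 12
Reactants: 15 2-[(3aS,4R,5R,7aR)-4-ethenyl-2,2,3a,5-tetramethylhexahydro-1,3-benzodioxol-5-yl]ethan-1-ol
Product: 16 2-[(3aS,4R,5R,7aR)-4-ethenyl-2,2,3a,5-tetramethylhexahydro-1,3-benzodioxol-5-yl]acetaldehyde
Conditions: Dess–Martin periodinane, CH2Cl2, rt
Reagents that add atoms: none
Why: Dess–Martin oxidation of the primary alcohol gives the C8 aldehyde, which has no α-stereocentre, and leaves the vinyl group untouched.

Step 13
Reactants: 17 3-hydroxy-3-methylbutan-2-one
Product: 18 3-methyl-3-[(triethylsilyl)oxy]butan-2-one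
Conditions: Et3SiOTf, 2,6-lutidine, CH2Cl2, 0 °C
Reagents that add atoms: triethylsilyl trifluoromethanesulfonate, CC[Si](CC)(CC)OS(=O)(=O)C(F)(F)F
Why: Silylation of a tertiary alcohol with a silyl triflate and a hindered base is standard and gives the ether that later carries C11.

Step 14
Reactants: 18 3-methyl-3-[(triethylsilyl)oxy]butan-2-one
Product: 19 N'-{3-methyl-3-[(triethylsilyl)oxy]butan-2-ylidene}-2,4,6-tri(propan-2-yl)benzenesulfonohydrazide
Conditions: 2,4,6-triisopropylbenzenesulfonohydrazide, PPTS (cat.), THF, rt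
Reagents that add atoms: 2,4,6-triisopropylbenzenesulfonohydrazide, CC(C)c1cc(C(C)C)c(S(=O)(=O)NN)c(C(C)C)c1
Why: Condensation of the methyl ketone with the arenesulfonyl hydrazide gives the hydrazone needed for the Shapiro reaction.

Step 15
Reactants: 16 2-[(3aS,4R,5R,7aR)-4-ethenyl-2,2,3a,5-tetramethylhexahydro-1,3-benzodioxol-5-yl]acetaldehyde; 19 N'-{3-methyl-3-[(triethylsilyl)oxy]butan-2-ylidene}-2,4,6-tri(propan-2-yl)benzenesulfonohydrazide
Product: 21 1-[(3aS,4R,5R,7aR)-4-ethenyl-2,2,3a,5-tetramethylhexahydro-1,3-benzodioxol-5-yl]-4-methyl-3-methylidene-4-[(triethylsilyl)oxy]pentan-2-ol (both C2 epimers), via alkenyllithium 20 (not isolated)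
Conditions: 19 (1.6 equiv), n-BuLi (3.3 equiv), THF, −78 to 0 °C; then 16, −78 °C; H2O
Reagents that add atoms: n-butyllithium, [Li]CCCC (lithium of 20 only)
Why: Shapiro reaction: double deprotonation (N–H and the methyl group, the only α-hydrogens), loss of sulfinate and dinitrogen give alkenyllithium 20, which adds to the aldehyde carbonyl; the new carbinol centre is uncontrolled and is removed in step 16.

Step 16
Reactants: 21 1-[(3aS,4R,5R,7aR)-4-ethenyl-2,2,3a,5-tetramethylhexahydro-1,3-benzodioxol-5-yl]-4-methyl-3-methylidene-4-[(triethylsilyl)oxy]pentan-2-ol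
Product: 22 1-[(3aS,4R,5R,7aR)-4-ethenyl-2,2,3a,5-tetramethylhexahydro-1,3-benzodioxol-5-yl]-4-methyl-3-methylidene-4-[(triethylsilyl)oxy]pentan-2-one
Conditions: Dess–Martin periodinane, CH2Cl2, 0 °C to rt
Reagents that add atoms: none
Why: Dess–Martin oxidation of the allylic alcohols converges both epimers to the α-methylene ketone under neutral conditions.

Step 17
Reactants: 22 1-[(3aS,4R,5R,7aR)-4-ethenyl-2,2,3a,5-tetramethylhexahydro-1,3-benzodioxol-5-yl]-4-methyl-3-methylidene-4-[(triethylsilyl)oxy]pentan-2-one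
Product: 23 (4aR,5S,6R,8aR)-5,8a-dimethyl-5,6-[(propane-2,2-diyl)bis(oxy)]-3-{2-[(triethylsilyl)oxy]propan-2-yl}-4a,5,6,7,8,8a-hexahydronaphthalen-2(1H)-one
Conditions: second-generation Grubbs catalyst RuCl2(=CHPh)(PCy3)(H2IMes) (10 mol %, in portions), toluene (2 mM), 80 °C, argon sparge
Reagents that add atoms: none
Why: The ruthenium benzylidene first exchanges with the unhindered monosubstituted C5 vinyl group, and the resulting C6 alkylidene adds intramolecularly across the C7 methylene of the enone to a ruthenacyclobutane whose cycloreversion releases the C6=C7 bond and a ruthenium methylidene, the loss of ethene making the sequence irreversible. The closest known reaction type is ring-closing metathesis of α-methylene ketones with terminal alkenes to 2-substituted cyclohex-2-enones. Ring B closes as a six-membered carbocycle from a 1,7-diene whose two arms sit on adjacent ring A carbons, which gives the trans-fused decalin. No stereocentre is created; C3, C4, C5 and C10 are carried unchanged, and the trans ring fusion follows from the trans relation of the C5 and C10 arms. The step needs initiation at the vinyl group and ring closure faster than vinyl–vinyl dimerisation; the electron-poor 1,1-disubstituted alkene neither initiates nor homodimerises, the two arms are held adjacent and diequatorial on the ring A chair, and high dilution with removal of ethene favours cyclisation. The tertiary hydroxyl is silylated so that it cannot chelate the alkylidene formed next to it.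

Step 18
Reactants: 23 (4aR,5S,6R,8aR)-5,8a-dimethyl-5,6-[(propane-2,2-diyl)bis(oxy)]-3-{2-[(triethylsilyl)oxy]propan-2-yl}-4a,5,6,7,8,8a-hexahydronaphthalen-2(1H)-one
Product: 24 (4aR,5S,6R,8aR)-5,6-dihydroxy-3-(2-hydroxypropan-2-yl)-5,8a-dimethyl-4a,5,6,7,8,8a-hexahydronaphthalen-2(1H)-one
Conditions: 1 M aq. HCl/THF (1:3), rt
Reagents that add atoms: none
Why: Aqueous acid hydrolysis removes the acetonide and the tertiary silyl ether in one operation and avoids basic conditions that could epimerise C5 through the dienolate.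

Step 19
Reactants: 25 tiglic acid
Product: 26 (2E)-2-methylbut-2-en-1-ol
Conditions: LiAlH4, Et2O, 0 °C to rt
Reagents that add atoms: none
Why: 1,2-Reduction of the conjugated acid with LiAlH4 gives the allylic alcohol with the E geometry retained.

Step 20
Reactants: 26 (2E)-2-methylbut-2-en-1-ol
Product: 27 [(2R,3R)-2,3-dimethyloxiran-2-yl]methanol
Conditions: Ti(OiPr)4 (10 mol %), D-(−)-diethyl tartrate (12 mol %), t-BuOOH, 4 Å molecular sieves, CH2Cl2, −20 °C
Reagents that add atoms: tert-butyl hydroperoxide, CC(C)(C)OO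
Why: Sharpless asymmetric epoxidation: with the D-(−)-tartrate the titanium-bound peroxide is delivered to the alkene face that gives the (2R,3R)-epoxy alcohol, both stereocentres arising from syn addition to the E alkene.

Step 21
Reactants: 27 [(2R,3R)-2,3-dimethyloxiran-2-yl]methanol
Product: 28 (2S,3R)-2,3-dimethyloxirane-2-carboxylic acid
Conditions: RuCl3·xH2O (2 mol %), NaIO4, MeCN/EtOAc/H2O, rt
Reagents that add atoms: water, O
Why: Ruthenium tetroxide oxidation (RuCl3/NaIO4) takes the primary alcohol to the acid without opening the epoxide; the change of descriptor at C2 is a priority change only.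

Step 22
Reactants: 28 (2S,3R)-2,3-dimethyloxirane-2-carboxylic acid
Product: 29 (2R,3S)-3-chloro-2-hydroxy-2-methylbutanoic acid
Conditions: HCl (4 M in dioxane), 0 °C to rt
Reagents that add atoms: hydrogen chloride, Cl
Why: Acid-mediated epoxide opening: chloride attacks C3 by SN2 with inversion because the carboxyl-bearing C2 is deactivated towards substitution, which gives the (2R,3S)-chlorohydrin.

Step 23
Reactants: 29 (2R,3S)-3-chloro-2-hydroxy-2-methylbutanoic acid
Product: 31 (2R,3S)-3-chloro-2-methyl-2-[(triethylsilyl)oxy]butanoic acid, via bis-silyl compound 30 (not isolated)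
Conditions: Et3SiOTf (2.2 equiv), 2,6-lutidine, CH2Cl2, −78 to 0 °C; then aq. NaHCO3/THF, then citric acid
Reagents that add atoms: triethylsilyl trifluoromethanesulfonate, CC[Si](CC)(CC)OS(=O)(=O)C(F)(F)F
Why: The silyl triflate silylates the tertiary hydroxyl and the acid, and the labile silyl ester is hydrolysed on work-up, leaving an acyl donor with no free hydroxyl that could self-acylate or close back to the epoxide.

Step 24
Reactants: 24 (4aR,5S,6R,8aR)-5,6-dihydroxy-3-(2-hydroxypropan-2-yl)-5,8a-dimethyl-4a,5,6,7,8,8a-hexahydronaphthalen-2(1H)-one; 31 (2R,3S)-3-chloro-2-methyl-2-[(triethylsilyl)oxy]butanoic acid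
Product: 33 (1S,2R,4aR,8aR)-1-hydroxy-7-(2-hydroxypropan-2-yl)-1,4a-dimethyl-6-oxo-1,2,3,4,4a,5,6,8a-octahydronaphthalen-2-yl (2R,3S)-3-chloro-2-methyl-2-[(triethylsilyl)oxy]butanoate, via mixed anhydride 32 (not isolated)
Conditions: 31 (2 equiv), 2,4,6-Cl3C6H2COCl, Et3N, toluene, rt; then 24, DMAP, toluene, rt to 50 °C
Reagents that add atoms: 2,4,6-trichlorobenzoyl chloride, O=C(Cl)c1c(Cl)cc(Cl)cc1Cl (its acyl group is held by 32 only)
Why: Yamaguchi esterification: mixed anhydride 32 acylates, under DMAP catalysis, the only secondary hydroxyl (C3) of the triol while the two tertiary hydroxyls stay unreactive, and no stereocentre is affected.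

Step 25
Reactants: 33 (1S,2R,4aR,8aR)-1-hydroxy-7-(2-hydroxypropan-2-yl)-1,4a-dimethyl-6-oxo-1,2,3,4,4a,5,6,8a-octahydronaphthalen-2-yl (2R,3S)-3-chloro-2-methyl-2-[(triethylsilyl)oxy]butanoate
Product: 34 (1S,2R,4aR,8aR)-1-hydroxy-7-(2-hydroxypropan-2-yl)-1,4a-dimethyl-6-oxo-1,2,3,4,4a,5,6,8a-octahydronaphthalen-2-yl (2R,3S)-3-chloro-2-hydroxy-2-methylbutanoate
Conditions: HF·pyridine, THF, 0 °C to rt
Reagents that add atoms: none
Why: Fluoride-mediated desilylation under slightly acidic conditions frees the tertiary hydroxyl of the side chain without closing the chlorohydrin to the epoxide.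

**Compound list**

1 | 3-methylcyclohex-2-en-1-one | CC1=CC(=O)CCC1 | starting material
2 | (1R)-3-methylcyclohex-2-en-1-ol | O[C@@H]1CCCC(C)=C1 | intermediate
3 | (3R)-3-[(1-ethoxyethenyl)oxy]-1-methylcyclohex-1-ene (ketene acetal) | CCOC(=C)O[C@@H]1CCCC(C)=C1 | intermediate
4 | ethyl 2-[(1R)-1-methylcyclohex-2-en-1-yl]acetate | CCOC(=O)C[C@@]1(C)CCCC=C1 | intermediate
5 | ethyl 2-[(1R)-1-methyl-4-oxocyclohex-2-en-1-yl]acetate | CCOC(=O)C[C@@]1(C)CCC(=O)C=C1 | intermediate
6 | ethyl 2-[(1R)-3-iodo-1-methyl-4-oxocyclohex-2-en-1-yl]acetate | CCOC(=O)C[C@@]1(C)CCC(=O)C(I)=C1 | intermediate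
7 | ethyl 2-[(1R)-1,3-dimethyl-4-oxocyclohex-2-en-1-yl]acetate | CCOC(=O)C[C@@]1(C)CCC(=O)C(C)=C1 | intermediate
8 | ethyl 2-[(1R,4S)-4-hydroxy-1,3-dimethylcyclohex-2-en-1-yl]acetate | CCOC(=O)C[C@@]1(C)CC[C@H](O)C(C)=C1 | intermediate
9 | ethyl 2-[(1R,4S)-4-{[1-(dimethylamino)ethenyl]oxy}-1,3-dimethylcyclohex-2-en-1-yl]acetate (ketene aminoacetal) | CCOC(=O)C[C@@]1(C)CC[C@H](OC(=C)N(C)C)C(C)=C1 | intermediate
10 | ethyl 2-[(1R,2R)-2-[2-(dimethylamino)-2-oxoethyl]-1,3-dimethylcyclohex-3-en-1-yl]acetate | CCOC(=O)C[C@@]1(C)CCC=C(C)[C@@H]1CC(=O)N(C)C | intermediate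
11 | ethyl 2-[(1R,2R,3S,4R)-2-[2-(dimethylamino)-2-oxoethyl]-3,4-dihydroxy-1,3-dimethylcyclohexyl]acetate | O[C@@H]1CC[C@](C)(CC(=O)OCC)[C@@H](CC(=O)N(C)C)[C@]1(C)O | intermediate
12 | ethyl 2-[(3aS,4R,5R,7aR)-4-[2-(dimethylamino)-2-oxoethyl]-2,2,3a,5-tetramethylhexahydro-1,3-benzodioxol-5-yl]acetate | CC1(C)O[C@@H]2CC[C@](C)(CC(=O)OCC)[C@@H](CC(=O)N(C)C)[C@]2(C)O1 | intermediate
13 | 2-[(3aS,4R,5R,7aR)-4-[2-(dimethylamino)ethyl]-2,2,3a,5-tetramethylhexahydro-1,3-benzodioxol-5-yl]ethan-1-ol | CC1(C)O[C@@H]2CC[C@](C)(CCO)[C@@H](CCN(C)C)[C@]2(C)O1 | intermediate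
14 | 2-[(3aS,4R,5R,7aR)-5-(2-hydroxyethyl)-2,2,3a,5-tetramethylhexahydro-1,3-benzodioxol-4-yl]-N,N-dimethylethan-1-amine N-oxide | CC1(C)O[C@@H]2CC[C@](C)(CCO)[C@@H](CC[N+](C)(C)[O-])[C@]2(C)O1 | intermediate
15 | 2-[(3aS,4R,5R,7aR)-4-ethenyl-2,2,3a,5-tetramethylhexahydro-1,3-benzodioxol-5-yl]ethan-1-ol | CC1(C)O[C@@H]2CC[C@](C)(CCO)[C@@H](C=C)[C@]2(C)O1 | intermediate
16 | 2-[(3aS,4R,5R,7aR)-4-ethenyl-2,2,3a,5-tetramethylhexahydro-1,3-benzodioxol-5-yl]acetaldehyde | CC1(C)O[C@@H]2CC[C@](C)(CC=O)[C@@H](C=C)[C@]2(C)O1 | intermediate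
17 | 3-hydroxy-3-methylbutan-2-one | CC(=O)C(C)(C)O | starting material
18 | 3-methyl-3-[(triethylsilyl)oxy]butan-2-one | CC(=O)C(C)(C)O[Si](CC)(CC)CC | intermediate
19 | N'-{3-methyl-3-[(triethylsilyl)oxy]butan-2-ylidene}-2,4,6-tri(propan-2-yl)benzenesulfonohydrazide | CC(=NNS(=O)(=O)c1c(C(C)C)cc(C(C)C)cc1C(C)C)C(C)(C)O[Si](CC)(CC)CC | intermediate
20 | {3-methyl-3-[(triethylsilyl)oxy]but-1-en-2-yl}lithium | [Li]C(=C)C(C)(C)O[Si](CC)(CC)CC | intermediate
21 | 1-[(3aS,4R,5R,7aR)-4-ethenyl-2,2,3a,5-tetramethylhexahydro-1,3-benzodioxol-5-yl]-4-methyl-3-methylidene-4-[(triethylsilyl)oxy]pentan-2-ol (both C2 epimers) | CC1(C)O[C@@H]2CC[C@](C)(CC(O)C(=C)C(C)(C)O[Si](CC)(CC)CC)[C@@H](C=C)[C@]2(C)O1 | intermediate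
22 | 1-[(3aS,4R,5R,7aR)-4-ethenyl-2,2,3a,5-tetramethylhexahydro-1,3-benzodioxol-5-yl]-4-methyl-3-methylidene-4-[(triethylsilyl)oxy]pentan-2-one | CC1(C)O[C@@H]2CC[C@](C)(CC(=O)C(=C)C(C)(C)O[Si](CC)(CC)CC)[C@@H](C=C)[C@]2(C)O1 | intermediate
23 | (4aR,5S,6R,8aR)-5,8a-dimethyl-5,6-[(propane-2,2-diyl)bis(oxy)]-3-{2-[(triethylsilyl)oxy]propan-2-yl}-4a,5,6,7,8,8a-hexahydronaphthalen-2(1H)-one | CC1(C)O[C@@H]2CC[C@]3(C)CC(=O)C(C(C)(C)O[Si](CC)(CC)CC)=C[C@H]3[C@]2(C)O1 | intermediate
24 | (4aR,5S,6R,8aR)-5,6-dihydroxy-3-(2-hydroxypropan-2-yl)-5,8a-dimethyl-4a,5,6,7,8,8a-hexahydronaphthalen-2(1H)-one | O[C@@H]1CC[C@]2(C)CC(=O)C(C(C)(C)O)=C[C@H]2[C@]1(C)O | intermediate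
25 | tiglic acid, (2E)-2-methylbut-2-enoic acid | C/C=C(\C)C(=O)O | starting material
26 | (2E)-2-methylbut-2-en-1-ol | C/C=C(\C)CO | intermediate
27 | [(2R,3R)-2,3-dimethyloxiran-2-yl]methanol | C[C@H]1O[C@]1(C)CO | intermediate
28 | (2S,3R)-2,3-dimethyloxirane-2-carboxylic acid | C[C@H]1O[C@]1(C)C(=O)O | intermediate
29 | (2R,3S)-3-chloro-2-hydroxy-2-methylbutanoic acid | C[C@H](Cl)[C@](C)(O)C(=O)O | intermediate
30 | triethylsilyl (2R,3S)-3-chloro-2-methyl-2-[(triethylsilyl)oxy]butanoate | C[C@H](Cl)[C@](C)(O[Si](CC)(CC)CC)C(=O)O[Si](CC)(CC)CC | intermediate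
31 | (2R,3S)-3-chloro-2-methyl-2-[(triethylsilyl)oxy]butanoic acid | C[C@H](Cl)[C@](C)(O[Si](CC)(CC)CC)C(=O)O | intermediate
32 | (2R,3S)-3-chloro-2-methyl-2-[(triethylsilyl)oxy]butanoic 2,4,6-trichlorobenzoic anhydride | C[C@H](Cl)[C@](C)(O[Si](CC)(CC)CC)C(=O)OC(=O)c1c(Cl)cc(Cl)cc1Cl | intermediate
33 | (1S,2R,4aR,8aR)-1-hydroxy-7-(2-hydroxypropan-2-yl)-1,4a-dimethyl-6-oxo-1,2,3,4,4a,5,6,8a-octahydronaphthalen-2-yl (2R,3S)-3-chloro-2-methyl-2-[(triethylsilyl)oxy]butanoate | C[C@H](Cl)[C@](C)(O[Si](CC)(CC)CC)C(=O)O[C@@H]1CC[C@]2(C)CC(=O)C(C(C)(C)O)=C[C@H]2[C@]1(C)O | intermediate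
34 | (1S,2R,4aR,8aR)-1-hydroxy-7-(2-hydroxypropan-2-yl)-1,4a-dimethyl-6-oxo-1,2,3,4,4a,5,6,8a-octahydronaphthalen-2-yl (2R,3S)-3-chloro-2-hydroxy-2-methylbutanoate | C[C@H](Cl)[C@](C)(O)C(=O)O[C@@H]1CC[C@]2(C)CC(=O)C(C(C)(C)O)=C[C@H]2[C@]1(C)O | target

**Step count and risks**

Total step count: 25. Longest linear sequence: 18 steps (steps 1–12, 15–18, 24 and 25).

Steps most likely to fail, in order of risk:

1. Step 17 (ring-closing metathesis). The C6 alkylidene may fail to add across the hindered, electron-poor methylene of the enone, so that coupling of two vinyl groups and catalyst decay outrun ring closure. The fallback closes ring B by an intramolecular aldol condensation in which C7 attacks a C6 aldehyde. It sets out from aldehyde 16: MeMgBr (THF, −78 °C) should give secondary alcohol F1, Dess–Martin oxidation methyl ketone F2, and the kinetic lithium enolate of the methyl group (LDA, THF, −78 °C) should add to acetone to give β-hydroxy ketone F3. Silylation (Et3SiOTf, 2,6-lutidine) should give triethylsilyl ether F4, ozonolysis of the vinyl group (O3, CH2Cl2, −78 °C; PPh3) keto aldehyde F5, and cyclisation with dehydration (piperidine, AcOH, benzene, reflux) should form the C6=C7 bond. The fallback comes back to the route at compound 23.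

2. Step 24 (esterification). Acyl transfer to the axial C3 hydroxyl may be slower than attack at the aroyl carbonyl of the mixed anhydride, because the acyl carbon is flanked by a fully substituted, silyloxy-bearing carbon. The fallback acylates with the smaller epoxy acid and brings in chloride afterwards. It sets out from triol 24 and epoxy acid 28: Yamaguchi esterification (2,4,6-Cl3C6H2COCl, Et3N, then DMAP, toluene) should give epoxy ester F6, and HCl (1 M in Et2O, CH2Cl2, −20 °C) should open the epoxide at C3 of the side chain with inversion. The fallback comes back to the route at target 34.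

3. Step 7 (Eschenmoser–Claisen rearrangement). Thermal elimination of the ketene aminoacetal to a cyclohexadiene may compete with the [3,3]-shift at the hindered C5 terminus. The fallback is an Ireland–Claisen rearrangement run at low temperature. It sets out from alcohol 8: acetylation (Ac2O, DMAP, pyridine) should give acetate F7, and LDA then Me3SiCl (THF, −78 °C) silyl ketene acetal F8, which should rearrange on warming to silyl ester F9. Aqueous work-up should give acid F10, and amide coupling (Me2NH·HCl, EDC·HCl, HOBt, i-Pr2NEt, CH2Cl2) comes back to the route at compound 10.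

**Further compounds**

F1 | step 17 | 1-[(3aS,4R,5R,7aR)-4-ethenyl-2,2,3a,5-tetramethylhexahydro-1,3-benzodioxol-5-yl]propan-2-ol (both C2 epimers) | CC1(C)O[C@@H]2CC[C@](C)(CC(C)O)[C@@H](C=C)[C@]2(C)O1
F2 | step 17 | 1-[(3aS,4R,5R,7aR)-4-ethenyl-2,2,3a,5-tetramethylhexahydro-1,3-benzodioxol-5-yl]propan-2-one | CC1(C)O[C@@H]2CC[C@](C)(CC(C)=O)[C@@H](C=C)[C@]2(C)O1
F3 | step 17 | 1-[(3aS,4R,5R,7aR)-4-ethenyl-2,2,3a,5-tetramethylhexahydro-1,3-benzodioxol-5-yl]-4-hydroxy-4-methylpentan-2-one | CC1(C)O[C@@H]2CC[C@](C)(CC(=O)CC(C)(C)O)[C@@H](C=C)[C@]2(C)O1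
F4 | step 17 | 1-[(3aS,4R,5R,7aR)-4-ethenyl-2,2,3a,5-tetramethylhexahydro-1,3-benzodioxol-5-yl]-4-methyl-4-[(triethylsilyl)oxy]pentan-2-one | CC1(C)O[C@@H]2CC[C@](C)(CC(=O)CC(C)(C)O[Si](CC)(CC)CC)[C@@H](C=C)[C@]2(C)O1
F5 | step 17 | (3aS,4R,5R,7aR)-2,2,3a,5-tetramethyl-5-{4-methyl-2-oxo-4-[(triethylsilyl)oxy]pentyl}hexahydro-1,3-benzodioxole-4-carbaldehyde | CC1(C)O[C@@H]2CC[C@](C)(CC(=O)CC(C)(C)O[Si](CC)(CC)CC)[C@@H](C=O)[C@]2(C)O1
F6 | step 24 | (1S,2R,4aR,8aR)-1-hydroxy-7-(2-hydroxypropan-2-yl)-1,4a-dimethyl-6-oxo-1,2,3,4,4a,5,6,8a-octahydronaphthalen-2-yl (2S,3R)-2,3-dimethyloxirane-2-carboxylate | C[C@H]1O[C@]1(C)C(=O)O[C@@H]2CC[C@]3(C)CC(=O)C(C(C)(C)O)=C[C@H]3[C@]2(C)O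
F7 | step 7 | ethyl 2-[(1R,4S)-4-(acetyloxy)-1,3-dimethylcyclohex-2-en-1-yl]acetate | CCOC(=O)C[C@@]1(C)CC[C@H](OC(C)=O)C(C)=C1
F8 | step 7 | ethyl 2-[(1R,4S)-1,3-dimethyl-4-({1-[(trimethylsilyl)oxy]ethenyl}oxy)cyclohex-2-en-1-yl]acetate | CCOC(=O)C[C@@]1(C)CC[C@H](OC(=C)O[Si](C)(C)C)C(C)=C1
F9 | step 7 | trimethylsilyl 2-[(1R,6R)-6-(2-ethoxy-2-oxoethyl)-2,6-dimethylcyclohex-2-en-1-yl]acetate | CCOC(=O)C[C@@]1(C)CCC=C(C)[C@@H]1CC(=O)O[Si](C)(C)C
F10 | step 7 | 2-[(1R,6R)-6-(2-ethoxy-2-oxoethyl)-2,6-dimethylcyclohex-2-en-1-yl]acetic acid | CCOC(=O)C[C@@]1(C)CCC=C(C)[C@@H]1CC(=O)O
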